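The cyclobutane (C4–C5–C11–C10, longipinane numbering; C1 ketone, C2=C3) is closed last by a ring-contractive 1,2-shift. In a 1-oxy-norbornene, the one-carbon bridge C10 migrates from the bridgehead carbinol C1 to C11 with loss of an endo bromide, and C1 becomes the enone carbonyl. The step exploits the C1 ketone next to bridgehead C11 of the four-membered ring and turns the bicyclo[2.2.1]heptene into the bicyclo[3.1.1]heptenone in one operation. The precursor, which contains a temporary C1–C10 bond, is built by an intramolecular Diels–Alder reaction of a 5,5-disubstituted silyloxycyclopentadiene with a tethered (E)-bromoalkene, which also forms the seven-membered ring.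

Key step: step 11

Remark: hydroxypivaldehyde 1, sold as its dimer, is taken to react as the monomer in step 1; atom labels C1–C11 in the text are those of the longipinane skeleton of the target and are also used for the precursors.

Step 1
Reactants: 1 3-hydroxy-2,2-dimethylpropanal
Product: 2 (E)-4-bromo-2,2-dimethylbut-3-en-1-ol
Conditions: CHBr3, CrBr2, THF, 23 °C
Reagents that add atoms: bromoform, BrC(Br)Br
Why: Takai olefination, in which the geminal dichromium carbenoid adds to the aldehyde and eliminates to give the (E)-bromoalkene (C5=C11), the free neopentyl alcohol being tolerated.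

Step 2
Reactants: 2 (E)-4-bromo-2,2-dimethylbut-3-en-1-ol
Product: 3 (E)-4-bromo-2,2-dimethylbut-3-enal
Conditions: Dess–Martin periodinane, NaHCO3, CH2Cl2, 0 → 23 °C
Reagents that add atoms: none
Why: Dess–Martin oxidation of the primary neopentyl alcohol should give the non-enolisable aldehyde without touching the bromoalkene.

Step 3
Reactants: 3 (E)-4-bromo-2,2-dimethylbut-3-enal
Product: 5 (1E,4R)-1-bromo-3,3-dimethylhepta-1,6-dien-4-ol, via O-borinate 4 (not isolated)
Conditions: (+)-Ipc2B(allyl), Et2O, −78 °C; then NaOH, H2O2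
Reagents that add atoms: (+)-B-allyldiisopinocampheylborane, C=CCB([C@H]1C[C@H]2C[C@H](C2(C)C)[C@@H]1C)[C@H]1C[C@H]2C[C@H](C2(C)C)[C@@H]1C
Why: Brown allylboration through a closed chair transition state, in which the (+)-reagent should deliver allyl to the Re face and so set C7 as R by reagent control.

Step 4
Reactants: 5 (1E,4R)-1-bromo-3,3-dimethylhepta-1,6-dien-4-ol
Product: 6 1-({[(1E,4R)-1-bromo-3,3-dimethylhepta-1,6-dien-4-yl]oxy}methyl)-4-methoxybenzene (PMB ether of 5)
Conditions: NaH, PMBCl, Bu4NI (cat.), DMF, 0 → 23 °C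
Reagents that add atoms: 4-methoxybenzyl chloride, COc1ccc(CCl)cc1
Why: Williamson etherification of the sodium alkoxide; the PMB group survives fluoride and base, supports 1,3-induction in step 7 and is removed oxidatively in step 13.

Step 5
Reactants: 6 PMB ether of 5
Product: 8 (3R,5E)-6-bromo-3-[(4-methoxybenzyl)oxy]-4,4-dimethylhex-5-enal, via diol 7 (not isolated)
Conditions: OsO4 (cat.), NaIO4, 2,6-lutidine, dioxane/H2O, 23 °C
Reagents that add atoms: sodium periodate, [Na+].[O-]I(=O)(=O)=O (oxygen passed on through catalytic osmium tetroxide, O=[Os](=O)(=O)=O)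
Why: Lemieux–Johnson cleavage, in which only the terminal alkene is dihydroxylated (the bromoalkene is electron-poor and neopentyl) and the diol is cleaved to the C9 aldehyde.

Step 6
Reactants: 9 3-methylcyclopent-2-en-1-one
Product: 11 trimethyl[(4-methylcyclopenta-1,3-dien-2-yl)oxy]silane, via lithium enolate 10 (not isolated)
Conditions: LiN(i-Pr)2, THF, −78 °C; then Me3SiCl; used cold at once
Reagents that add atoms: chlorotrimethylsilane, C[Si](C)(C)Cl
Why: Kinetic α′-deprotonation of the enone and O-silylation should give the cross-conjugated 2-silyloxydiene regiospecifically, immediate use avoiding 1,5-hydrogen shifts.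

Step 7
Reactants: 8 (3R,5E)-6-bromo-3-[(4-methoxybenzyl)oxy]-4,4-dimethylhex-5-enal; 11 trimethyl[(4-methylcyclopenta-1,3-dien-2-yl)oxy]silane
Product: 12 5-[(1R,3R,5E)-6-bromo-1-hydroxy-3-[(4-methoxybenzyl)oxy]-4,4-dimethylhex-5-en-1-yl]-3-methylcyclopent-2-en-1-one (both epimers at ring C5)
Conditions: BF3·OEt2, CH2Cl2, −78 °C; aqueous NaHCO3 work-up
Reagents that add atoms: none
Why: Mukaiyama aldol addition through an open transition state, in which 1,3-anti induction from the β-OPMB stereocentre (polar, non-chelate model) should set C9 as R; the C10–H centre is unimportant because step 8 planarises it.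

Step 8
Reactants: 12 aldol adduct (C10 epimers)
Product: 14 (5S)-5-[(1R,3R,5E)-6-bromo-1-hydroxy-3-[(4-methoxybenzyl)oxy]-4,4-dimethylhex-5-en-1-yl]-3,5-dimethylcyclopent-2-en-1-one, via dilithium dianion 13 (not isolated)
Conditions: LiN(i-Pr)2 (2.2 equiv), THF, −78 → −40 °C; then MeI, DMPU, −78 → −20 °C
Reagents that add atoms: iodomethane, CI
Why: Fráter–Seebach-type alkylation, in which the lithium-bridged alkoxide–enolate chelate holds the C9–O bond in the enolate plane so that iodomethane should enter anti to the C8 chain and set the quaternary C10 with its methyl group.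

Step 9
Reactants: 14 methylated aldol
Product: 15 tert-butyl{[(5S)-5-{(1R,3R,5E)-6-bromo-1-[(tert-butyldimethylsilyl)oxy]-3-[(4-methoxybenzyl)oxy]-4,4-dimethylhex-5-en-1-yl}-3,5-dimethylcyclopenta-1,3-dien-1-yl]oxy}dimethylsilane
Conditions: TBSOTf, Et3N, CH2Cl2, −78 → 0 °C
Reagents that add atoms: tert-butyldimethylsilyl trifluoromethanesulfonate, CC(C)(C)[Si](C)(C)OS(=O)(=O)C(F)(F)F
Why: Silyl triflate/amine soft enolisation; with the α′ carbon quaternary only γ-deprotonation at the ring CH2 is open, giving a 1-silyloxycyclopenta-1,3-diene that cannot isomerise by 1,5-hydrogen shift, while the C9 hydroxyl is silylated in the same operation.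

Step 10
Reactants: 15 bis-silyl diene
Product: 16 Diels–Alder adduct: norbornene with bridgeheads C1 (OTBS) and C4, alkene C2=C3 (3-methyl), bridge C11–C5 (11-endo-bromo, C6 exo on C5), one-carbon bridge C10 (methyl syn to the alkene) and the seven-membered ring C4–C5–C6–C7(OPMB)–C8–C9(OTBS)–C10
Conditions: PhMe (high dilution), BHT, sealed tube, 180 °C
Reagents that add atoms: none
Why: Intramolecular Diels–Alder reaction of a cyclopentadiene tethered through its sp3 carbon; the neopentyl dienophile carbon C5 should bond to the unsubstituted terminus C4 and C11 to the silyloxy-bearing C1, the tether forces C6 exo so that the (E)-alkene places bromine endo, and C4, C5, C11 and C1 all follow from C10.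

Step 11
Reactants: 16 Diels–Alder adduct
Product: 18 (4R,5S,7R,9R,10R,11R)-9-hydroxy-7-[(4-methoxybenzyl)oxy]longipin-2-en-1-one, via bromo diol 17 (not isolated)
Conditions: Bu4NF, THF, 0 → 60 °C
Reagents that add atoms: none
Why: Proposed new method: fluoride cleaves both silyl ethers and the bridgehead C1 alkoxide of 17 pushes the C1–C10 σ-bond, which lies antiperiplanar to the endo C11–Br bond, onto C11 as bromide leaves, so that C1 becomes the carbonyl conjugated with C2=C3 (anionic semipinacol 1,2-shift). The closest known reaction types are the base-induced semipinacol ring contraction of cyclic halohydrins and the semibenzilic (quasi-Favorskii) shift of bicyclo[2.2.1] α-halo ketones, and the step is the reverse of the pinene-to-bornyl chloride Wagner–Meerwein shift, made downhill here by C=O formation and enone conjugation. The cyclobutane C4–C5–C11–C10 is closed by this 1,2-alkyl shift, an intramolecular backside displacement at C11 by the migrating σ-bond through a three-centre transition state. C11 is formed with inversion and C10 migrates with retention, so both follow from the endo bromide and the configuration of 16, while C4, C5, C7 and C9 are untouched. The step needs migration of C10 and not of the vinylic C2, which is secured because only the C1–C10 bond is antiperiplanar to the endo C–Br bond, and epoxide closure and anti-elimination are geometrically impossible at the bridgehead. A reversible oxy-anion retro-Diels–Alder reaction would only return the dienolate of 14.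

Step 12
Reactants: 18 9-hydroxy-7-PMB-oxy longipinenone
Product: 19 (4R,5S,7R,9R,10R,11R)-7-[(4-methoxybenzyl)oxy]-9-[(E)-2-methylbut-2-enoyloxy]longipin-2-en-1-one
Conditions: tigloyl chloride, Et3N, DMAP (cat.), CH2Cl2, 0 → 40 °C
Reagents that add atoms: tigloyl chloride, C/C=C(\C)C(Cl)=O
Why: DMAP-catalysed acylation of the only free hydroxyl should install the (E)-ester at C9 without touching any stereocentre.

Step 13
Reactants: 19 9-tiglate 7-PMB ether
Product: 20 (4R,5S,7R,9R,10R,11R)-7-hydroxy-9-[(E)-2-methylbut-2-enoyloxy]longipin-2-en-1-one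
Conditions: DDQ, CH2Cl2/pH 7 buffer, 0 → 23 °C
Reagents that add atoms: none
Why: Oxidative PMB cleavage (benzylic hydride abstraction by DDQ, then hydrolysis of the oxocarbenium ion) should free C7–OH while the electron-poor enone and tiglate stay inert.

Step 14
Reactants: 20 7-hydroxy 9-tiglate
Product: 21 (4R,5S,7R,9R,10R,11R)-7-[(Z)-2-methylbut-2-enoyloxy]-9-[(E)-2-methylbut-2-enoyloxy]longipin-2-en-1-one (CNP0236543.4)
Conditions: angelic acid, 2,4,6-trichlorobenzoyl chloride, Et3N, PhMe, 23 °C; then 20, 80 °C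
Reagents that add atoms: angelic acid, C/C=C(/C)C(=O)O
Why: Yamaguchi esterification through the mixed anhydride, run without a nucleophilic catalyst to avoid Z→E isomerisation, should acylate C7–OH and give the target.

Compound list
1 | 3-hydroxy-2,2-dimethylpropanal (hydroxypivaldehyde) | OCC(C)(C)C=O | starting material
2 | (E)-4-bromo-2,2-dimethylbut-3-en-1-ol | OCC(C)(C)/C=C/Br | intermediate
3 | (E)-4-bromo-2,2-dimethylbut-3-enal | O=CC(C)(C)/C=C/Br | intermediate
4 | diisopinocampheylborinate ester of 5 | C=CC[C@@H](OB([C@H]1C[C@H]2C[C@H](C2(C)C)[C@@H]1C)[C@H]1C[C@H]2C[C@H](C2(C)C)[C@@H]1C)C(C)(C)/C=C/Br | intermediate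
5 | (1E,4R)-1-bromo-3,3-dimethylhepta-1,6-dien-4-ol | C=CC[C@@H](O)C(C)(C)/C=C/Br | intermediate
6 | 1-({[(1E,4R)-1-bromo-3,3-dimethylhepta-1,6-dien-4-yl]oxy}methyl)-4-methoxybenzene | C=CC[C@@H](OCc1ccc(OC)cc1)C(C)(C)/C=C/Br | intermediate
7 | (4R,6E)-7-bromo-4-[(4-methoxybenzyl)oxy]-5,5-dimethylhept-6-ene-1,2-diol (C2 epimers) | OCC(O)C[C@@H](OCc1ccc(OC)cc1)C(C)(C)/C=C/Br | intermediate
8 | (3R,5E)-6-bromo-3-[(4-methoxybenzyl)oxy]-4,4-dimethylhex-5-enal | O=CC[C@@H](OCc1ccc(OC)cc1)C(C)(C)/C=C/Br | intermediate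
9 | 3-methylcyclopent-2-en-1-one | CC1=CC(=O)CC1 | starting material
10 | lithium 4-methylcyclopenta-1,3-dien-2-olate | CC1=CC(O[Li])=CC1 | intermediate
11 | trimethyl[(4-methylcyclopenta-1,3-dien-2-yl)oxy]silane | CC1=CC(O[Si](C)(C)C)=CC1 | intermediate
12 | 5-[(1R,3R,5E)-6-bromo-1-hydroxy-3-[(4-methoxybenzyl)oxy]-4,4-dimethylhex-5-en-1-yl]-3-methylcyclopent-2-en-1-one (ring C5 epimers) | O=C1C=C(C)CC1[C@H](O)C[C@@H](OCc2ccc(OC)cc2)C(C)(C)/C=C/Br | intermediate
13 | dilithium alkoxide–dienolate of 12 | CC1=CC(O[Li])=C(C1)[C@H](O[Li])C[C@@H](OCc2ccc(OC)cc2)C(C)(C)/C=C/Br | intermediate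
14 | (5S)-5-[(1R,3R,5E)-6-bromo-1-hydroxy-3-[(4-methoxybenzyl)oxy]-4,4-dimethylhex-5-en-1-yl]-3,5-dimethylcyclopent-2-en-1-one | O=C1C=C(C)C[C@@]1(C)[C@H](O)C[C@@H](OCc2ccc(OC)cc2)C(C)(C)/C=C/Br | intermediate
15 | tert-butyl{[(5S)-5-{(1R,3R,5E)-6-bromo-1-[(tert-butyldimethylsilyl)oxy]-3-[(4-methoxybenzyl)oxy]-4,4-dimethylhex-5-en-1-yl}-3,5-dimethylcyclopenta-1,3-dien-1-yl]oxy}dimethylsilane | CC(C)(C)[Si](C)(C)OC1=CC(C)=C[C@@]1(C)[C@H](O[Si](C)(C)C(C)(C)C)C[C@@H](OCc2ccc(OC)cc2)C(C)(C)/C=C/Br | intermediate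
16 | Diels–Alder adduct: 11-endo-bromo-1,9-bis(tert-butyldimethylsilyloxy)-7-[(4-methoxybenzyl)oxy] norbornene with C10 bonded to C1 and C4 (configuration at C4, C5, C7, C9, C10 as in 21) | COc1ccc(CO[C@@H]2C[C@@H](O[Si](C)(C)C(C)(C)C)[C@@]3(C)[C@]4(O[Si](C)(C)C(C)(C)C)C=C(C)[C@H]3[C@@H]([C@H]4Br)C2(C)C)cc1 | intermediate
17 | 1,9-diol of 16 (bridgehead C1–OH, formed as its alkoxide; endo bromide at C11) | COc1ccc(CO[C@@H]2C[C@@H](O)[C@@]3(C)[C@]4(O)C=C(C)[C@H]3[C@@H]([C@H]4Br)C2(C)C)cc1 | intermediate
18 | (4R,5S,7R,9R,10R,11R)-9-hydroxy-7-[(4-methoxybenzyl)oxy]longipin-2-en-1-one | COc1ccc(CO[C@@H]2C[C@@H](O)[C@@]3(C)[C@@H]4C(=O)C=C(C)[C@H]3[C@@H]4C2(C)C)cc1 | intermediate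
19 | (4R,5S,7R,9R,10R,11R)-7-[(4-methoxybenzyl)oxy]-9-[(E)-2-methylbut-2-enoyloxy]longipin-2-en-1-one | COc1ccc(CO[C@@H]2C[C@@H](OC(=O)/C(C)=C/C)[C@@]3(C)[C@@H]4C(=O)C=C(C)[C@H]3[C@@H]4C2(C)C)cc1 | intermediate
20 | (4R,5S,7R,9R,10R,11R)-7-hydroxy-9-[(E)-2-methylbut-2-enoyloxy]longipin-2-en-1-one | O[C@@H]1C[C@@H](OC(=O)/C(C)=C/C)[C@@]2(C)[C@@H]3C(=O)C=C(C)[C@H]2[C@@H]3C1(C)C | intermediate
21 | (4R,5S,7R,9R,10R,11R)-7-angeloyloxy-9-tigloyloxylongipin-2-en-1-one | C/C=C(/C)C(=O)O[C@@H]1C[C@@H](OC(=O)/C(C)=C/C)[C@@]2(C)[C@@H]3C(=O)C=C(C)[C@H]2[C@@H]3C1(C)C | target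

Total step count: 14. Longest linear sequence: 13 steps (steps 1–5 and 7–14); step 6 is a one-step side branch.

Steps most likely to fail

Step 11 (labelled step). The bridgehead alkoxide may stay as the unreactive bromo alcohol or revert by oxy-anion cycloreversion instead of undergoing the C10 shift. The fallback uses known chemistry and replaces the concerted shift by a fragmentation–recombination sequence. It sets out from 17, isolated by running the desilylation at 0 °C. Dess–Martin oxidation touches only the secondary C9 alcohol and should give the β-hydroxy ketone with the bridgehead C1–OH intact, F1. KN(SiMe3)2 in THF (−78 → 0 °C) then triggers a strain-releasing retro-aldol cleavage of the C1–C10 bond to the ring-opened C10 potassium enolate of the cis-fused 11-bromo bicyclo[5.4.0]undecadienedione, F2. Its enolate carbon closes the cyclobutane by 4-exo-tet C-alkylation of the α′-bromo enone with inversion at C11, as in classical bicyclo[3.1.1]heptane syntheses; O-alkylation is excluded because the enolate oxygen is held on the far side of the seven-membered ring. This gives the 7-PMB-oxy longipin-2-ene-1,9-dione, F3. Corey–Bakshi–Shibata reduction ((S)-Me-CBS, BH3·SMe2, −30 °C) of the saturated C9 ketone, which should react before the hindered conjugated C1 ketone, returns the route to 18.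

Step 10. The neopentyl, electronically neutral bromoalkene may add too slowly, so that the diene is lost to desilylation or alkyl shifts before cycloaddition. The fallback activates the dienophile with boron and sets out from 15. Bromine–lithium exchange (t-BuLi, Et2O, −78 °C) and trapping with Cy2BCl should give the (E)-alkenyl(dicyclohexyl)borane, F4. Its low-lying vacant orbital should let the intramolecular Diels–Alder reaction run at 23–50 °C to the 11-endo-boryl adduct, F5. Oxidation (NaBO3·4H2O, retention) should give the 11-endo alcohol, F6, and MsCl/Et3N its mesylate, F7. Bu4NF then removes the silyl groups and the same 1,2-shift, now with a sulfonate leaving group, comes back to the route at 18.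

Step 14. Acylation of the neopentyl C7 alcohol may be slow, and under forcing conditions the (Z)-acyl unit may isomerise to the (E)-isomer. The fallback builds the (Z)-alkene on the ester and sets out from 20. DCC/DMAP coupling with 2-[bis(2,2,2-trifluoroethoxy)phosphoryl]propanoic acid should give the 7-O-phosphonopropanoate, F8. Still–Gennari olefination (KN(SiMe3)2, 18-crown-6, THF, −78 °C; acetaldehyde) should then give the (Z)-2-methylbut-2-enoate and so arrive at 21.

Further compounds
F1 | step 11 | 9-oxo analogue of 17 (C9 ketone, bridgehead C1–OH, 11-endo-bromide) | COc1ccc(CO[C@@H]2CC(=O)[C@@]3(C)[C@]4(O)C=C(C)[C@H]3[C@@H]([C@H]4Br)C2(C)C)cc1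
F2 | step 11 | potassium C10 enolate of the C1–C10-cleaved cis-fused 11-bromo-7-[(4-methoxybenzyl)oxy]bicyclo[5.4.0]undecadiene-1,9-dione | COc1ccc(CO[C@@H]2CC([O-])=C(C)[C@H]3C(C)=CC(=O)[C@H](Br)[C@H]3C2(C)C)cc1.[K+]
F3 | step 11 | (4R,5S,7R,10R,11R)-7-[(4-methoxybenzyl)oxy]longipin-2-ene-1,9-dione | COc1ccc(CO[C@@H]2CC(=O)[C@@]3(C)[C@@H]4C(=O)C=C(C)[C@H]3[C@@H]4C2(C)C)cc1
F4 | step 10 | (E)-alkenyl(dicyclohexyl)borane analogue of 15 (BCy2 in place of Br) | CC(C)(C)[Si](C)(C)OC1=CC(C)=C[C@@]1(C)[C@H](O[Si](C)(C)C(C)(C)C)C[C@@H](OCc2ccc(OC)cc2)C(C)(C)/C=C/B(C3CCCCC3)C3CCCCC3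
F5 | step 10 | 11-endo-(dicyclohexylboryl) analogue of 16 | COc1ccc(CO[C@@H]2C[C@@H](O[Si](C)(C)C(C)(C)C)[C@@]3(C)[C@]4(O[Si](C)(C)C(C)(C)C)C=C(C)[C@H]3[C@@H]([C@H]4B(C5CCCCC5)C5CCCCC5)C2(C)C)cc1
F6 | step 10 | 11-endo-hydroxy analogue of 16 | COc1ccc(CO[C@@H]2C[C@@H](O[Si](C)(C)C(C)(C)C)[C@@]3(C)[C@]4(O[Si](C)(C)C(C)(C)C)C=C(C)[C@H]3[C@@H]([C@H]4O)C2(C)C)cc1
F7 | step 10 | 11-endo-methanesulfonate of F6 | COc1ccc(CO[C@@H]2C[C@@H](O[Si](C)(C)C(C)(C)C)[C@@]3(C)[C@]4(O[Si](C)(C)C(C)(C)C)C=C(C)[C@H]3[C@@H]([C@H]4OS(C)(=O)=O)C2(C)C)cc1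
F8 | step 14 | 7-O-{2-[bis(2,2,2-trifluoroethoxy)phosphoryl]propanoyl} ester of 20 | CC(C(=O)O[C@@H]1C[C@@H](OC(=O)/C(C)=C/C)[C@@]2(C)[C@@H]3C(=O)C=C(C)[C@H]2[C@@H]3C1(C)C)P(=O)(OCC(F)(F)F)OCC(F)(F)F
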